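**Retrosynthetic overview**
1. The C15–O bond is made last: target 19 from trienoic acid 17 and acetic acid by an E-selective 4,1-hydroacetoxylation of the side-chain 2-substituted 1,3-diene, which also fixes the 13E alkene.
2. Acid 17 comes from vinyl acid 14 by hydroboration and Suzuki–Miyaura coupling with chloroprene (C12–C13).
3. Ring A is formed second: diene 11 and methacrolein in a catalyst-controlled, formyl-exo Diels–Alder reaction (C2–C3 and C4–C5; sets C4 and C5), then CHO to CO2H.
4. Ring B is bought as 2-methylcyclohex-2-en-1-one: C8 by asymmetric conjugate methylation, C9 by enolate vinylation, the diene by enol triflate formation and Stille coupling.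

Assumption: the SMILES is read as (4S,5S,8R,9S,13E)-15-acetoxy-ent-halima-1(10),13-dien-18-oic acid; chiral ligands and catalysts are named as the enantiomers that give the configurations drawn, and the antipode is used if the sense of induction proves opposite.

**Step 1**
Reactants: 1 2-methylcyclohex-2-en-1-one; 2 trimethylaluminium
Product: 4 trimethyl{[(3R)-2,3-dimethylcyclohex-1-en-1-yl]oxy}silane, via dimethylaluminium enolate 3 (not isolated)
Conditions: AlMe3 (1.3 equiv), copper thiophene-2-carboxylate CuO2C(C4H3S) (2 mol %), (R,S,S)-binaphthol bis(1-phenylethyl)amine phosphoramidite (4 mol %), Et2O, −30 °C; then Me3SiOTf, −30 °C to rt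
Reagents that add atoms: trimethylsilyl trifluoromethanesulfonate, C[Si](C)(C)OS(=O)(=O)C(F)(F)F
Why: Copper-catalysed asymmetric conjugate addition of a methyl group to the enone sets the secondary methyl stereocentre (3R, C8 of the target) under ligand control, and O-silylation of the aluminium enolate stores the enolate regiochemistry.

**Step 2**
Reactants: 4 trimethyl{[(3R)-2,3-dimethylcyclohex-1-en-1-yl]oxy}silane; 5 bromoethene
Product: 7 (2S,3R)-2-ethenyl-2,3-dimethylcyclohexan-1-one, via lithium enolate 6 (not isolated)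
Conditions: MeLi, THF, 0 °C to rt; then 5, Pd2(dba)3 (2.5 mol %), P(t-Bu)3 (10 mol %), THF, 25 to 40 °C
Reagents that add atoms: none
Why: Palladium-catalysed α-vinylation of the regiodefined lithium enolate (ketone α-alkenylation); the vinyl group enters anti to the adjacent C3 methyl, which sets the quaternary centre (2S, C9) with the two methyls cis.

**Step 3**
Reactants: 7 (2S,3R)-2-ethenyl-2,3-dimethylcyclohexan-1-one
Product: 9 (5R,6S)-6-ethenyl-5,6-dimethylcyclohex-1-en-1-yl trifluoromethanesulfonate, via potassium enolate 8 (not isolated)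
Conditions: KN(SiMe3)2, THF, −78 °C; PhNTf2, −78 to 0 °C
Reagents that add atoms: N-phenylbis(trifluoromethanesulfonimide), O=S(=O)(N(c1ccccc1)S(=O)(=O)C(F)(F)F)C(F)(F)F
Why: Enol triflate formation; the ketone can enolise only toward its single α-CH2 because the other α-carbon is quaternary, and no stereocentre is touched.

**Step 4**
Reactants: 9 (5R,6S)-6-ethenyl-5,6-dimethylcyclohex-1-en-1-yl trifluoromethanesulfonate; 10 tributyl(ethenyl)stannane
Product: 11 (5R,6S)-1,6-diethenyl-5,6-dimethylcyclohex-1-ene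
Conditions: Pd(PPh3)4 (5 mol %), LiCl (3 equiv), THF, 65 °C
Reagents that add atoms: none
Why: Stille cross-coupling of the hindered alkenyl triflate (chloride-promoted) gives the semicyclic 1,3-diene, held s-cis by the neighbouring quaternary carbon.

**Step 5**
Reactants: 11 (5R,6S)-1,6-diethenyl-5,6-dimethylcyclohex-1-ene; 12 2-methylprop-2-enal
Product: 13 (1S,5S,6R,8aS)-5-ethenyl-1,5,6-trimethyl-1,2,3,5,6,7,8,8a-octahydronaphthalene-1-carbaldehyde
Conditions: (S)-o-tolyl CBS oxazaborolidine (20 mol %), Tf2NH (18 mol %), CH2Cl2, −78 to −40 °C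
Reagents that add atoms: none
Why: Catalytic asymmetric Diels–Alder reaction that closes ring A with the 1(10)-alkene in place: the 1,2-dialkyl diene reacts "ortho" (quaternary C4 to the ring terminus C5), 2-substituted acroleins react in the formyl-exo mode on the cationic oxazaborolidine so CHO ends cis to H5, and because the two half-chairs of the diene shield opposite faces about equally, the catalyst chooses the diene face and sets C4 and C5 (1S,8aS).

**Step 6**
Reactants: 13 (1S,5S,6R,8aS)-5-ethenyl-1,5,6-trimethyl-1,2,3,5,6,7,8,8a-octahydronaphthalene-1-carbaldehyde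
Product: 14 (1S,5S,6R,8aS)-5-ethenyl-1,5,6-trimethyl-1,2,3,5,6,7,8,8a-octahydronaphthalene-1-carboxylic acid
Conditions: NaClO2, NaH2PO4, 2-methylbut-2-ene, t-BuOH/H2O, 0 °C to rt
Reagents that add atoms: sodium chlorite, [Na+].[O-]Cl=O
Why: Pinnick oxidation converts the non-enolisable neopentyl aldehyde to the acid under buffered conditions, with the alkenes protected by the hypochlorite scavenger.

**Step 7**
Reactants: 14 (1S,5S,6R,8aS)-5-ethenyl-1,5,6-trimethyl-1,2,3,5,6,7,8,8a-octahydronaphthalene-1-carboxylic acid; 15 2-chlorobuta-1,3-diene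
Product: 17 (1S,5S,6R,8aS)-1,5,6-trimethyl-5-(3-methylidenepent-4-en-1-yl)-1,2,3,5,6,7,8,8a-octahydronaphthalene-1-carboxylic acid, via alkylborane 16 (not isolated)
Conditions: 9-BBN-H dimer (1.1 equiv), THF, 0 °C to rt; then 15, Pd(OAc)2 (5 mol %), SPhos (10 mol %), aq K3PO4, THF, 50 °C (sealed); dilute HCl work-up
Reagents that add atoms: none
Why: Anti-Markovnikov hydroboration of the only monosubstituted alkene (the acid is masked in the flask as its acyloxyborane), then B-alkyl Suzuki–Miyaura coupling with the alkenyl chloride, builds the 2-substituted diene without touching the ring alkene.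

**Step 8**
Reactants: 17 (1S,5S,6R,8aS)-1,5,6-trimethyl-5-(3-methylidenepent-4-en-1-yl)-1,2,3,5,6,7,8,8a-octahydronaphthalene-1-carboxylic acid; 18 acetic acid
Product: 19 (1S,5S,6R,8aS)-5-[(3E)-5-acetyloxy-3-methylpent-3-en-1-yl]-1,5,6-trimethyl-1,2,3,5,6,7,8,8a-octahydronaphthalene-1-carboxylic acid
Conditions: Pd2(dba)3 (2.5 mol %), Xantphos (6 mol %), AcOH/toluene 1:4, 40 °C
Reagents that add atoms: none
Why: Proposed new method: a palladium-hydride 4,1-hydroacetoxylation of a 2-alkylbuta-1,3-diene, in which AcOH adds oxidatively to zerovalent palladium to give H–Pd–OAc, the s-cis η4-bound diene takes the hydride at the exocyclic CH2 (C16) to give the more substituted η3-allyl with the new methyl anti and the chain syn (a geometry that cannot scramble without a tertiary η1-alkyl), and acetate attacks the unhindered CH2 terminus (C15), so the C15–O bond and the 13E alkene form together while the hindered ring alkene and the tertiary acid stay untouched; the closest known reactions are palladium-hydride hydroamination and linear prenylation with isoprene and the iron-catalysed 1,4-hydroboration of myrcene-type dienes, but a linear, E-selective addition of a carboxylic acid to such a diene has not been shown.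

**Compound list**
1 | 2-methylcyclohex-2-en-1-one | CC1=CCCCC1=O | starting material
2 | trimethylaluminium | C[Al](C)C | starting material
3 | dimethylaluminium (3R)-2,3-dimethylcyclohex-1-en-1-olate | CC1=C(O[Al](C)C)CCC[C@H]1C | intermediate
4 | trimethyl{[(3R)-2,3-dimethylcyclohex-1-en-1-yl]oxy}silane | CC1=C(O[Si](C)(C)C)CCC[C@H]1C | intermediate
5 | bromoethene | C=CBr | starting material
6 | lithium (3R)-2,3-dimethylcyclohex-1-en-1-olate | CC1=C([O-])CCC[C@H]1C.[Li+] | intermediate
7 | (2S,3R)-2-ethenyl-2,3-dimethylcyclohexan-1-one | C=C[C@]1(C)C(=O)CCC[C@H]1C | intermediate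
8 | potassium (5R,6S)-6-ethenyl-5,6-dimethylcyclohex-1-en-1-olate | C=C[C@]1(C)C([O-])=CCC[C@H]1C.[K+] | intermediate
9 | (5R,6S)-6-ethenyl-5,6-dimethylcyclohex-1-en-1-yl trifluoromethanesulfonate | C=C[C@]1(C)C(OS(=O)(=O)C(F)(F)F)=CCC[C@H]1C | intermediate
10 | tributyl(ethenyl)stannane | C=C[Sn](CCCC)(CCCC)CCCC | starting material
11 | (5R,6S)-1,6-diethenyl-5,6-dimethylcyclohex-1-ene | C=C[C@]1(C)C(C=C)=CCC[C@H]1C | intermediate
12 | 2-methylprop-2-enal (methacrolein) | CC(=C)C=O | starting material
13 | (1S,5S,6R,8aS)-5-ethenyl-1,5,6-trimethyl-1,2,3,5,6,7,8,8a-octahydronaphthalene-1-carbaldehyde | C=C[C@]1(C)C2=CCC[C@](C)(C=O)[C@H]2CC[C@H]1C | intermediate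
14 | (1S,5S,6R,8aS)-5-ethenyl-1,5,6-trimethyl-1,2,3,5,6,7,8,8a-octahydronaphthalene-1-carboxylic acid | C=C[C@]1(C)C2=CCC[C@](C)(C(=O)O)[C@H]2CC[C@H]1C | intermediate
15 | 2-chlorobuta-1,3-diene (chloroprene) | C=CC(Cl)=C | starting material
16 | 9-borabicyclo[3.3.1]nonan-9-yl (1S,5S,6R,8aS)-5-[2-(9-borabicyclo[3.3.1]nonan-9-yl)ethyl]-1,5,6-trimethyl-1,2,3,5,6,7,8,8a-octahydronaphthalene-1-carboxylate | B1(C2CCCC1CCC2)CC[C@]3(C)C4=CCC[C@](C)(C(=O)OB5C6CCCC5CCC6)[C@H]4CC[C@H]3C | intermediate
17 | (1S,5S,6R,8aS)-1,5,6-trimethyl-5-(3-methylidenepent-4-en-1-yl)-1,2,3,5,6,7,8,8a-octahydronaphthalene-1-carboxylic acid (ent-halima-1(10),13(16),14-trien-18-oic acid) | C=CC(=C)CC[C@]1(C)C2=CCC[C@](C)(C(=O)O)[C@H]2CC[C@H]1C | intermediate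
18 | acetic acid | CC(=O)O | starting material
19 | (1S,5S,6R,8aS)-5-[(3E)-5-acetyloxy-3-methylpent-3-en-1-yl]-1,5,6-trimethyl-1,2,3,5,6,7,8,8a-octahydronaphthalene-1-carboxylic acid (15-acetoxy-ent-halima-1(10),13E-dien-18-oic acid) | CC(=O)OC/C=C(\C)CC[C@]1(C)C2=CCC[C@](C)(C(=O)O)[C@H]2CC[C@H]1C | target

**Step count and risks**
Total step count: 8. Longest linear sequence: 8 steps (1 to 19).

The three steps most likely to fail:

Step 5 (Diels–Alder). Regiochemistry, the formyl-exo mode and the diene face must all go the right way; the exo/endo ratio with a semicyclic diene is the weakest point. If the formyl group goes endo instead, that preference is used rather than fought. 2-Methylidenepropane-1,3-diol is mono-silylated (NaH, t-BuMe2SiCl) to 2-({[tert-butyl(dimethyl)silyl]oxy}methyl)prop-2-en-1-ol F2 and oxidised with MnO2 to 2-({[tert-butyl(dimethyl)silyl]oxy}methyl)prop-2-enal F3. Diene 11 and F3 under the antipodal (R)-o-tolyl CBS oxazaborolidinium catalyst give the formyl-endo adduct (1R,5S,6R,8aS)-1-({[tert-butyl(dimethyl)silyl]oxy}methyl)-5-ethenyl-5,6-dimethyl-1,2,3,5,6,7,8,8a-octahydronaphthalene-1-carbaldehyde F4, in which the formyl group sits where the C4 methyl belongs and the oxygenated carbon where the carboxyl belongs. Wolff–Kishner reduction (N2H4·H2O, KOH, diethylene glycol, 200 °C) turns CHO into that methyl and cleaves the silyl ether, giving [(1S,5S,6R,8aS)-5-ethenyl-1,5,6-trimethyl-1,2,3,5,6,7,8,8a-octahydronaphthalen-1-yl]methanol F5. Jones oxidation (CrO3, H2SO4, acetone, 0 °C) returns to the route at acid 14. This fallback does not help if regiochemistry or facial control is the failure.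

Step 8 (new hydroacetoxylation). It may give branched or Z acetate, or isomerised dienes. The fallback sets out from vinyl acid 14 and uses a preformed E-alkene in a C–C coupling. But-2-yn-1-ol is hydrozirconated (Cp2ZrHCl) and iodinated to (2E)-3-iodobut-2-en-1-ol F6. Acid 14 is hydroborated as in step 7 to alkylborane 16, which is coupled with F6 (PdCl2(dppf), aq K3PO4, THF/DMF, 50 °C) to give (1S,5S,6R,8aS)-5-[(3E)-5-hydroxy-3-methylpent-3-en-1-yl]-1,5,6-trimethyl-1,2,3,5,6,7,8,8a-octahydronaphthalene-1-carboxylic acid F7 (ent-halimic acid). Acetylation (Ac2O, pyridine, cat. DMAP, aqueous work-up to hydrolyse any mixed anhydride) gives 19.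

Step 2 (enolate vinylation). Forming a quaternary centre by palladium-catalysed vinylation of a tetrasubstituted enolate may be slow or poorly diastereoselective. The fallback sets out from silyl enol ether 4: MeLi regenerates lithium enolate 6, which adds to phenyl vinyl sulfoxide (THF, −78 to 0 °C) anti to the C3 methyl to give (2S,3R)-2,3-dimethyl-2-[2-(phenylsulfinyl)ethyl]cyclohexan-1-one F1. Thermal sulfoxide syn-elimination (toluene, CaCO3, 110 °C) gives vinyl ketone 7.

**Further compounds**
F1 | step 2 | (2S,3R)-2,3-dimethyl-2-[2-(phenylsulfinyl)ethyl]cyclohexan-1-one | O=S(CC[C@]1(C)C(=O)CCC[C@H]1C)c1ccccc1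
F2 | step 5 | 2-({[tert-butyl(dimethyl)silyl]oxy}methyl)prop-2-en-1-ol | C=C(CO)CO[Si](C)(C)C(C)(C)C
F3 | step 5 | 2-({[tert-butyl(dimethyl)silyl]oxy}methyl)prop-2-enal | C=C(C=O)CO[Si](C)(C)C(C)(C)C
F4 | step 5 | (1R,5S,6R,8aS)-1-({[tert-butyl(dimethyl)silyl]oxy}methyl)-5-ethenyl-5,6-dimethyl-1,2,3,5,6,7,8,8a-octahydronaphthalene-1-carbaldehyde | C=C[C@]1(C)C2=CCC[C@](C=O)(CO[Si](C)(C)C(C)(C)C)[C@H]2CC[C@H]1C
F5 | step 5 | [(1S,5S,6R,8aS)-5-ethenyl-1,5,6-trimethyl-1,2,3,5,6,7,8,8a-octahydronaphthalen-1-yl]methanol | C=C[C@]1(C)C2=CCC[C@](C)(CO)[C@H]2CC[C@H]1C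
F6 | step 8 | (2E)-3-iodobut-2-en-1-ol | OC/C=C(\C)I
F7 | step 8 | (1S,5S,6R,8aS)-5-[(3E)-5-hydroxy-3-methylpent-3-en-1-yl]-1,5,6-trimethyl-1,2,3,5,6,7,8,8a-octahydronaphthalene-1-carboxylic acid | OC/C=C(\C)CC[C@]1(C)C2=CCC[C@](C)(C(=O)O)[C@H]2CC[C@H]1C
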